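**Retrosynthetic overview**
1. The oxolane is the only ring and is closed last. Its C5–O bond and the tertiary C–Br bond form together in a 5-exo bromoetherification of acyclic dienol 20, with Br+ made by a vanadium-dependent haloperoxidase (KBr/H2O2).
2. 20 ⇒ diol 18 (allylic OH → Cl) ⇒ alkyne 15 ((E)-CH=CHBr by hydrozirconation/NBS) ⇒ aldehyde 14 (Ohira–Bestmann).
3. The (E)-CH=C(CH3)CH2O unit ⇒ cross metathesis of terminal alkene 8 with methacrolein.
4. The C–O/C–Cl pair ⇒ Ti-directed chloride opening of epoxy alcohol 6 ⇒ catalytic Sharpless epoxidation of achiral (Z)-dienol 5.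
5. 5 ⇒ propargyl alcohol (anti-carbomagnesiation/iodination, then Stille allylation).

Assumption: the SMILES is read as (2S,3S,5S,2'S), with bromovinyl, ring Cl and side chain all on one face of the oxolane. The haloperoxidase is taken as available by standard recombinant expression.

**Step 1**
Reactants: 1 prop-2-yn-1-ol
Product: 3 (2Z)-3-iodo-2-methylprop-2-en-1-ol, via vinylmagnesium alkoxide 2 (not isolated)
Conditions: MeMgBr (3 equiv), CuI (10 mol %), THF/Et2O, −10 °C → rt, 16 h; then I2 (1.3 equiv), −20 °C → rt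
Reagents that add atoms: methylmagnesium bromide, C[Mg]Br; iodine, II
Why: In this Cu-catalysed anti-carbomagnesiation of a propargylic alkoxide, chelation holds Mg cis to CH2O, and iodinolysis with retention gives only the Z iodide.

**Step 2**
Reactants: 3 (2Z)-3-iodo-2-methylprop-2-en-1-ol; 4 allyltributylstannane
Product: 5 (2Z)-2-methylhexa-2,5-dien-1-ol
Conditions: PdCl2(MeCN)2 (5 mol %), DMF, rt; careful concentration (volatile)
Reagents that add atoms: none
Why: Stille coupling of an alkenyl iodide keeps the alkene geometry, the unsubstituted allyl group has no regiochemical ambiguity, and the free OH is tolerated.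

**Step 3**
Reactants: 5 (2Z)-2-methylhexa-2,5-dien-1-ol
Product: 6 [(2S,3R)-2-methyl-3-(prop-2-en-1-yl)oxiran-2-yl]methanol
Conditions: Ti(OiPr)4 (10 mol %), L-(+)-DET (13 mol %), TBHP (2 equiv, anhydrous), 4 Å MS, CH2Cl2, −20 °C, 24–48 h
Reagents that add atoms: tert-butyl hydroperoxide, CC(C)(C)OO
Why: In this Katsuki–Sharpless asymmetric epoxidation, the Ti/L-(+)-tartrate catalyst delivers oxygen to the face that gives 2S (the sense seen with nerol), the Z geometry fixes 3R, the terminal alkene is untouched, and about 90 % ee is usual for this olefin class.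

**Step 4**
Reactants: 6 [(2S,3R)-2-methyl-3-(prop-2-en-1-yl)oxiran-2-yl]methanol
Product: 7 (2S,3S)-3-chloro-2-methylhex-5-ene-1,2-diol
Conditions: ClTi(OiPr)3 (2 equiv), CH2Cl2, 0 °C → rt; aq. tartaric acid work-up
Reagents that add atoms: chlorotitanium triisopropoxide, CC(C)O[Ti](Cl)(OC(C)C)OC(C)C
Why: In this Ti-chelate-directed SN2 opening of a 2,3-epoxy alcohol, chloride attacks the distal secondary carbon with inversion (3R → 3S), while the quaternary carbon keeps its C–O bond because it is hindered and deactivated by CH2O–Ti.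

**Step 5**
Reactants: 7 (2S,3S)-3-chloro-2-methylhex-5-ene-1,2-diol
Product: 8 (2S,3S)-3-chloro-2-methyl-1,2-bis(triethylsilyloxy)hex-5-ene
Conditions: TESOTf (2.6 equiv), 2,6-lutidine (4 equiv), CH2Cl2, −78 → 0 °C
Reagents that add atoms: triethylsilyl triflate, CC[Si](CC)(CC)OS(=O)(=O)C(F)(F)F
Why: Silyl triflate silylation caps even the hindered tertiary OH, and the weak base cannot close the chlorohydrin back to the epoxide.

**Step 6**
Reactants: 8 (2S,3S)-3-chloro-2-methyl-1,2-bis(triethylsilyloxy)hex-5-ene; 9 methacrolein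
Product: 10 (2E,5S,6S)-5-chloro-2,6-dimethyl-6,7-bis(triethylsilyloxy)hept-2-enal
Conditions: 9 (8 equiv), Hoveyda–Grubbs II (5 mol %), CH2Cl2, 40 °C, 16 h
Reagents that add atoms: none
Why: Olefin cross metathesis of an unhindered terminal alkene with excess methacrolein gives the conjugated trisubstituted enal with high E selectivity, and it is run before any alkyne or vinyl bromide is present.

**Step 7**
Reactants: 10 (2E,5S,6S)-5-chloro-2,6-dimethyl-6,7-bis(triethylsilyloxy)hept-2-enal
Product: 11 (2E,5S,6S)-5-chloro-2,6-dimethyl-6,7-bis(triethylsilyloxy)hept-2-en-1-ol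
Conditions: DIBAL-H (1.2 equiv), CH2Cl2, −78 °C; Rochelle salt
Reagents that add atoms: none
Why: This clean 1,2-reduction of the enal at low temperature uses no base, so vinylogous loss of HCl is avoided.

**Step 8**
Reactants: 11 (2E,5S,6S)-5-chloro-2,6-dimethyl-6,7-bis(triethylsilyloxy)hept-2-en-1-ol
Product: 12 (2S,3S,5E)-7-(tert-butyldiphenylsilyloxy)-3-chloro-2,6-dimethyl-1,2-bis(triethylsilyloxy)hept-5-ene
Conditions: TBDPSCl (1.2 equiv), imidazole (2.5 equiv), CH2Cl2, 0 °C → rt
Reagents that add atoms: tert-butyldiphenylsilyl chloride, CC(C)(C)[Si](Cl)(c1ccccc1)c1ccccc1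
Why: Standard silylation installs an acid-robust group that is orthogonal to the primary TES ether.

**Step 9**
Reactants: 12 (2S,3S,5E)-7-(tert-butyldiphenylsilyloxy)-3-chloro-2,6-dimethyl-1,2-bis(triethylsilyloxy)hept-5-ene
Product: 13 (2S,3S,5E)-7-(tert-butyldiphenylsilyloxy)-3-chloro-2,6-dimethyl-2-(triethylsilyloxy)hept-5-en-1-ol
Conditions: PPTS (0.2 equiv), MeOH/CH2Cl2 1:4, 0 °C, followed by TLC
Reagents that add atoms: none
Why: In this acid-catalysed methanolysis the primary TES ether cleaves far faster than the tertiary TES or the TBDPS ether, and acidic medium excludes silyl migration.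

**Step 10**
Reactants: 13 (2S,3S,5E)-7-(tert-butyldiphenylsilyloxy)-3-chloro-2,6-dimethyl-2-(triethylsilyloxy)hept-5-en-1-ol
Product: 14 (2S,3S,5E)-7-(tert-butyldiphenylsilyloxy)-3-chloro-2,6-dimethyl-2-(triethylsilyloxy)hept-5-enal
Conditions: DMP (1.3 equiv), CH2Cl2, 0 °C → rt
Reagents that add atoms: none
Why: Dess–Martin oxidation gives an aldehyde with no α-hydrogen, so neither epimerisation nor β-elimination of chloride can occur.

**Step 11**
Reactants: 14 (2S,3S,5E)-7-(tert-butyldiphenylsilyloxy)-3-chloro-2,6-dimethyl-2-(triethylsilyloxy)hept-5-enal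
Product: 15 (3S,4S,6E)-8-(tert-butyldiphenylsilyloxy)-4-chloro-3,7-dimethyl-3-(triethylsilyloxy)oct-6-en-1-yne
Conditions: Ohira–Bestmann reagent (1.5 equiv), K2CO3 (2 equiv), MeOH, 0 °C → rt
Reagents that add atoms: dimethyl (1-diazo-2-oxopropyl)phosphonate, COP(=O)(OC)C(=[N+]=[N-])C(C)=O
Why: Seyferth–Gilbert homologation (Ohira–Bestmann variant) works well on non-enolisable α-quaternary aldehydes, and the capped tertiary oxygen cannot displace the neighbouring chloride.

**Step 12**
Reactants: 15 (3S,4S,6E)-8-(tert-butyldiphenylsilyloxy)-4-chloro-3,7-dimethyl-3-(triethylsilyloxy)oct-6-en-1-yne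
Product: 17 (1E,3S,4S,6E)-1-bromo-8-(tert-butyldiphenylsilyloxy)-4-chloro-3,7-dimethyl-3-(triethylsilyloxy)octa-1,6-diene, via alkenylzirconocene chloride 16 (not isolated)
Conditions: Cp2Zr(H)Cl (1.6 equiv), THF, rt, 45 min, dark; NBS (1.6 equiv), 0 °C, 15 min
Reagents that add atoms: N-bromosuccinimide, O=C1CCC(=O)N1Br; Schwartz reagent, [H][Zr](Cl)(C1C=CC=C1)C1C=CC=C1 (its Zr stays only in 16)
Why: Hydrozirconation adds H and Zr syn with Zr at the terminus, and bromodezirconation with retention gives only the E vinyl bromide, free of the halogen scrambling of chromium methods.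

**Step 13**
Reactants: 17 (1E,3S,4S,6E)-1-bromo-8-(tert-butyldiphenylsilyloxy)-4-chloro-3,7-dimethyl-3-(triethylsilyloxy)octa-1,6-diene
Product: 18 (2E,5S,6S,7E)-8-bromo-5-chloro-2,6-dimethylocta-2,7-diene-1,6-diol
Conditions: HF·pyridine (excess), pyridine, THF, 0 °C → rt, 16 h (PE vessel)
Reagents that add atoms: none
Why: Fluoride desilylation in acidic medium removes both silyl groups without ever forming the tertiary alkoxide that would expel chloride to give an epoxide.

**Step 14**
Reactants: 18 (2E,5S,6S,7E)-8-bromo-5-chloro-2,6-dimethylocta-2,7-diene-1,6-diol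
Product: 20 (1E,3S,4S,6E)-1-bromo-4,8-dichloro-3,7-dimethylocta-1,6-dien-3-ol, via allylic mesylate 19 (not isolated)
Conditions: MsCl (1.15 equiv), 2,4,6-collidine (1.5 equiv), LiCl (3 equiv), DMF, 0 °C, 2 h
Reagents that add atoms: lithium chloride, [Li+].[Cl-]; methanesulfonyl chloride, CS(=O)(=O)Cl (its mesyl group stays only in 19)
Why: In this Collington–Meyers allylic chlorination only the primary allylic OH is mesylated, and direct SN2 by chloride occurs without allylic shift or E/Z loss.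

**Step 15**
Reactants: 20 (1E,3S,4S,6E)-1-bromo-4,8-dichloro-3,7-dimethylocta-1,6-dien-3-ol
Product: 21 (2S,3S,5S)-5-[(2S)-2-bromo-1-chloropropan-2-yl]-2-[(E)-2-bromoethenyl]-3-chloro-2-methyloxolane
Conditions: vanadium-dependent haloperoxidase (recombinant Curvularia inaequalis V-chloroperoxidase, ca. 200 nM), KBr (1.5 equiv), H2O2 (1.3 equiv, syringe pump, 8 h), Na3VO4 (50 µM), citrate buffer (0.1 M, pH 5)/MeCN 4:1, 25 °C; chromatography
Reagents that add atoms: potassium bromide, [K+].[Br-]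
Why: In this chemoenzymatic bromoetherification the haloperoxidase turns bromide and H2O2 into HOBr, which attacks only the electron-richer trisubstituted alkene; 5-exo capture by the tertiary OH is strictly anti, so the E alkene can give only the (5S,2'S)/(5R,2'R) pair; the CH2Cl group weakens the pull towards the 6-endo oxane; and an envelope transition state with C–Cl and the reacting alkene pseudo-equatorial favours the 3,5-cis (5S,2'S) isomer (moderate dr expected, isomers separated).

**Compound list**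
1 | prop-2-yn-1-ol | C#CCO | starting material
2 | bromomagnesium (2Z)-3-(bromomagnesio)-2-methylprop-2-en-1-olate | Br[Mg]OC/C(C)=C\[Mg]Br | intermediate (not isolated)
3 | (2Z)-3-iodo-2-methylprop-2-en-1-ol | OC/C(C)=C\I | intermediate
4 | allyltributylstannane | C=CC[Sn](CCCC)(CCCC)CCCC | starting material
5 | (2Z)-2-methylhexa-2,5-dien-1-ol | OC/C(C)=C\CC=C | intermediate
6 | [(2S,3R)-2-methyl-3-(prop-2-en-1-yl)oxiran-2-yl]methanol | C=CC[C@H]1O[C@@]1(C)CO | intermediate
7 | (2S,3S)-3-chloro-2-methylhex-5-ene-1,2-diol | C=CC[C@H](Cl)[C@](C)(CO)O | intermediate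
8 | (2S,3S)-3-chloro-2-methyl-1,2-bis(triethylsilyloxy)hex-5-ene | C=CC[C@H](Cl)[C@](C)(CO[Si](CC)(CC)CC)O[Si](CC)(CC)CC | intermediate
9 | methacrolein (2-methylprop-2-enal) | CC(=C)C=O | starting material
10 | (2E,5S,6S)-5-chloro-2,6-dimethyl-6,7-bis(triethylsilyloxy)hept-2-enal | O=C/C(C)=C/C[C@H](Cl)[C@](C)(CO[Si](CC)(CC)CC)O[Si](CC)(CC)CC | intermediate
11 | (2E,5S,6S)-5-chloro-2,6-dimethyl-6,7-bis(triethylsilyloxy)hept-2-en-1-ol | OC/C(C)=C/C[C@H](Cl)[C@](C)(CO[Si](CC)(CC)CC)O[Si](CC)(CC)CC | intermediate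
12 | (2S,3S,5E)-7-(tert-butyldiphenylsilyloxy)-3-chloro-2,6-dimethyl-1,2-bis(triethylsilyloxy)hept-5-ene | CC(C)(C)[Si](OC/C(C)=C/C[C@H](Cl)[C@](C)(CO[Si](CC)(CC)CC)O[Si](CC)(CC)CC)(c1ccccc1)c1ccccc1 | intermediate
13 | (2S,3S,5E)-7-(tert-butyldiphenylsilyloxy)-3-chloro-2,6-dimethyl-2-(triethylsilyloxy)hept-5-en-1-ol | CC(C)(C)[Si](OC/C(C)=C/C[C@H](Cl)[C@](C)(CO)O[Si](CC)(CC)CC)(c1ccccc1)c1ccccc1 | intermediate
14 | (2S,3S,5E)-7-(tert-butyldiphenylsilyloxy)-3-chloro-2,6-dimethyl-2-(triethylsilyloxy)hept-5-enal | CC(C)(C)[Si](OC/C(C)=C/C[C@H](Cl)[C@](C)(C=O)O[Si](CC)(CC)CC)(c1ccccc1)c1ccccc1 | intermediate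
15 | (3S,4S,6E)-8-(tert-butyldiphenylsilyloxy)-4-chloro-3,7-dimethyl-3-(triethylsilyloxy)oct-6-en-1-yne | CC(C)(C)[Si](OC/C(C)=C/C[C@H](Cl)[C@](C)(C#C)O[Si](CC)(CC)CC)(c1ccccc1)c1ccccc1 | intermediate
16 | (E)-alkenylzirconocene chloride of 15 (Cp rings drawn η1 in the SMILES) | CC(C)(C)[Si](OC/C(C)=C/C[C@H](Cl)[C@](C)(/C=C/[Zr](Cl)(C1C=CC=C1)C1C=CC=C1)O[Si](CC)(CC)CC)(c1ccccc1)c1ccccc1 | intermediate (not isolated)
17 | (1E,3S,4S,6E)-1-bromo-8-(tert-butyldiphenylsilyloxy)-4-chloro-3,7-dimethyl-3-(triethylsilyloxy)octa-1,6-diene | CC(C)(C)[Si](OC/C(C)=C/C[C@H](Cl)[C@](C)(/C=C/Br)O[Si](CC)(CC)CC)(c1ccccc1)c1ccccc1 | intermediate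
18 | (2E,5S,6S,7E)-8-bromo-5-chloro-2,6-dimethylocta-2,7-diene-1,6-diol | OC/C(C)=C/C[C@H](Cl)[C@](C)(/C=C/Br)O | intermediate
19 | (2E,5S,6S,7E)-8-bromo-5-chloro-6-hydroxy-2,6-dimethylocta-2,7-dien-1-yl methanesulfonate | CS(=O)(=O)OC/C(C)=C/C[C@H](Cl)[C@](C)(/C=C/Br)O | intermediate (not isolated)
20 | (1E,3S,4S,6E)-1-bromo-4,8-dichloro-3,7-dimethylocta-1,6-dien-3-ol | ClC/C(C)=C/C[C@H](Cl)[C@](C)(/C=C/Br)O | intermediate
21 | (2S,3S,5S)-5-[(2S)-2-bromo-1-chloropropan-2-yl]-2-[(E)-2-bromoethenyl]-3-chloro-2-methyloxolane | C[C@@](Br)(CCl)[C@@H]1C[C@H](Cl)[C@](C)(/C=C/Br)O1 | target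

**Totals**
Total step count: 15. Longest linear sequence: 15 (from 1).

**Three steps most likely to fail**

Step 15 (enzymatic bromoetherification).
- Risks: water may capture the bromonium ion to give a bromohydrin, some 6-endo oxane may form, and face selectivity is only moderate.
- Fallback, setting out from 20 and coming back at 21: give up hypobromite made in water and transfer Br+ from a stoichiometric donor in a dry, non-nucleophilic medium. Use 2,4,4,6-tetrabromocyclohexa-2,5-dienone (1.1 equiv) in MeNO2 at −20 °C.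
- If face selectivity is the limit, use NBS with a chiral Brønsted acid or a cinchona-type Lewis base catalyst in toluene at −40 °C, screening both antipodes. The catalyst, not the substrate, then chooses the alkene face.
- It makes no new compound (F0).

Step 4 (regiochemistry of chloride opening).
- Risk: partial attack at the tertiary carbon.
- Fallback, setting out from 6 and coming back at 7: make the quaternary carbon electronically unattackable by turning CH2OH into an ester.
- TEMPO/PhI(OAc)2 in MeCN–H2O gives (2R,3R)-2-methyl-3-(prop-2-en-1-yl)oxirane-2-carboxylic acid F1.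
- F1 is esterified at once with TMSCHN2 to methyl (2R,3R)-2-methyl-3-(prop-2-en-1-yl)oxirane-2-carboxylate F2.
- LiCl/Amberlyst 15 in MeCN opens this glycidate only at the β-carbon with inversion, giving methyl (2S,3S)-3-chloro-2-hydroxy-2-methylhex-5-enoate F3.
- DIBAL-H (CH2Cl2, −78 → 0 °C) reduces the ester to 7.

Step 6 (cross metathesis to a trisubstituted enal).
- Risks: low conversion and homodimerisation.
- Fallback, setting out from 8 and coming back at 11: build the alkene by carbonyl olefination.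
- Ozonolysis (O3, CH2Cl2, −78 °C; PPh3) gives (3S,4S)-3-chloro-4-methyl-4,5-bis(triethylsilyloxy)pentanal F4, which is used at once.
- The weakly basic stabilised ylide Ph3P=C(CH3)CO2Et (CH2Cl2, rt) gives ethyl (2E,5S,6S)-5-chloro-2,6-dimethyl-6,7-bis(triethylsilyloxy)hept-2-enoate F5 with high E selectivity.
- DIBAL-H (2.3 equiv, −78 °C) gives 11.

**Further compounds**
F0 | step 15 | none | none
F1 | step 4 | (2R,3R)-2-methyl-3-(prop-2-en-1-yl)oxirane-2-carboxylic acid | C=CC[C@H]1O[C@@]1(C)C(=O)O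
F2 | step 4 | methyl (2R,3R)-2-methyl-3-(prop-2-en-1-yl)oxirane-2-carboxylate | C=CC[C@H]1O[C@@]1(C)C(=O)OC
F3 | step 4 | methyl (2S,3S)-3-chloro-2-hydroxy-2-methylhex-5-enoate | C=CC[C@H](Cl)[C@](C)(C(=O)OC)O
F4 | step 6 | (3S,4S)-3-chloro-4-methyl-4,5-bis(triethylsilyloxy)pentanal | O=CC[C@H](Cl)[C@](C)(CO[Si](CC)(CC)CC)O[Si](CC)(CC)CC
F5 | step 6 | ethyl (2E,5S,6S)-5-chloro-2,6-dimethyl-6,7-bis(triethylsilyloxy)hept-2-enoate | CCOC(=O)/C(C)=C/C[C@H](Cl)[C@](C)(CO[Si](CC)(CC)CC)O[Si](CC)(CC)CC
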